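The route cuts the cycloheptane between its CH2 carbon and the CH(OAng) carbon (Ang = angeloyl). The key step is an intramolecular aldol addition of a methyl ketone enolate to a neopentyl aldehyde, both held cis-1,3 on the cyclobutane of a preformed bicyclo[3.1.1]heptane, followed in the same flask by lactonisation of the aldolate onto the ester on the neighbouring quaternary carbon. One operation closes the seven-membered ring, fixes the CH–O centre (only the epimer cis to the future CH2OAng carbon can lactonise) and tells apart the three oxygens of the CH(O)–CH2–CH(O)/CH2O array. The precursor comes from an intramolecular vinylketene–alkene (2+2) cycloaddition, malonate attachment and esterase desymmetrisation.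

Key step: step 16

Remarks (before the steps)
- Skeleton numbering used below (own numbering): C1 = quaternary carbon bearing CH3 (C13) and the CH2O carbon C12; C2 = cyclobutane CH bonded to C1; C3 = bridgehead next to the ketone; C4 = ketone carbon; C5 = enone CH; C6 = methyl-bearing enone carbon (methyl C15); C7 = second bridgehead; C8 = quaternary cyclobutane carbon (methyl C14); C9 = CH(OAng); C10 = ring CH2; C11 = CH(OAc). O4, O9, O11 are the oxygens on these carbons. Rings: cyclobutane C2–C3–C8–C7, cyclohexenone C3–C4–C5–C6–C7–C2, cycloheptane C1–C2–C3–C8–C9–C10–C11.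
- In the bicyclo[3.1.1]heptane names of 11–22, ring atoms 1, 2, 3, 4, 5, 6, 7 are skeleton C7, C6, C5, C4, C3, C2, C8.
- Assumption: the (S,S) antipode of the bisphosphoramide gives the 5S alcohol 4 (otherwise its mirror image is used), and pig liver esterase gives the R half-ester 18, the sense expected for 2-methylmalonates with a large second substituent.

Step 1
Reactants: 1 methyl 3-methylbut-2-enoate
Product: 2 (1Z)-tert-butyl[(1-methoxy-3-methylbuta-1,3-dien-1-yl)oxy]dimethylsilane
Conditions: LiN(iPr)2, THF, −78 °C; TBSCl, DMPU, −78 → 0 °C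
Reagents that add atoms: tert-butyldimethylsilyl chloride C[Si](C)(Cl)C(C)(C)C
Why: Kinetic γ-deprotonation of the enoate and O-silylation of the extended enolate (silyl ketene acetal formation) should give the dienolate needed for a vinylogous Mukaiyama aldol reaction; its ketene acetal geometry does not matter in the open transition state of step 2.

Step 2
Reactants: 2 silyl dienolate; 3 3-methylbut-2-enal
Product: 4 methyl (2E,5S)-5-hydroxy-3,7-dimethylocta-2,6-dienoate
Conditions: SiCl4 (1.1 equiv), (S,S)-bisphosphoramide (pentamethylene-linked, from N,N'-dimethyl-1,1'-binaphthyl-2,2'-diamine, 5 mol %), iPr2NEt (cat.), CH2Cl2, −78 °C; aq. NaHCO3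
Reagents that add atoms: none
Why: Lewis-base-activated SiCl4 vinylogous Mukaiyama aldol addition, in which the chiral phosphoramide-bound trichlorosilyl cation binds the enal and the dienolate attacks through its γ-carbon in an open transition state, should give the E-enoate and set the carbinol centre (later C4) as S under catalyst control.

Step 3
Reactants: 4 hydroxy ester
Product: 5 methyl (2E,5S)-3,7-dimethyl-5-(triethylsilyloxy)octa-2,6-dienoate
Conditions: Et3SiCl, imidazole, DMF, 0 °C → rt
Reagents that add atoms: chlorotriethylsilane CC[Si](Cl)(CC)CC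
Why: Standard silylation; the triethylsilyl group is chosen because it can later be removed in the presence of the primary TBS ether.

Step 4
Reactants: 5 silyl ether
Product: 6 methyl (2E,5S,6E)-8-hydroxy-3,7-dimethyl-5-(triethylsilyloxy)octa-2,6-dienoate
Conditions: SeO2 (0.3 equiv), t-BuOOH (2 equiv), CH2Cl2, 0 °C → rt
Reagents that add atoms: tert-butyl hydroperoxide CC(C)(C)OO (terminal oxidant; the oxygen is passed on by catalytic selenium dioxide O=[Se]=O)
Why: SeO2-catalysed allylic oxidation (ene reaction then [2,3]-sigmatropic shift) attacks the electron-rich trisubstituted alkene at its E-methyl group, so the (E)-allylic alcohol should form, and this geometry later decides which substituent of C8 faces C2.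

Step 5
Reactants: 6 allylic alcohol
Product: 7 methyl (2E,5S,6E)-8-(tert-butyldimethylsilyloxy)-3,7-dimethyl-5-(triethylsilyloxy)octa-2,6-dienoate
Conditions: TBSCl, imidazole, DMF, 0 °C → rt
Reagents that add atoms: tert-butyldimethylsilyl chloride C[Si](C)(Cl)C(C)(C)C
Why: Standard silylation of the primary allylic alcohol.

Step 6
Reactants: 7 bis-silyl ether ester
Product: 8 potassium (2E,5S,6E)-8-(tert-butyldimethylsilyloxy)-3,7-dimethyl-5-(triethylsilyloxy)octa-2,6-dienoate
Conditions: KOSiMe3, THF, rt
Reagents that add atoms: potassium trimethylsilanolate C[Si](C)(C)[O-].[K+]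
Why: Nucleophilic cleavage of the methyl ester by trimethylsilanolate gives the anhydrous potassium carboxylate without acid or aqueous base, which the acid-labile TES ether should tolerate.

Step 7
Reactants: 8 potassium carboxylate
Product: 11 (1R,4S,5R,7R)-7-[(tert-butyldimethylsilyloxy)methyl]-7-methyl-2-methylidene-4-(triethylsilyloxy)bicyclo[3.1.1]heptan-6-one, via acid chloride 9 (not isolated), via vinylketene 10 (not isolated)
Conditions: (COCl)2, CH2Cl2, 0 °C; then slow addition to Et3N, toluene, 110 °C (high dilution)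
Reagents that add atoms: none
Why: Oxalyl chloride converts the carboxylate salt into the acid chloride without free HCl, triethylamine removes HCl through the γ-methyl to give a vinylketene, and the intramolecular ketene–alkene (2+2) cycloaddition known for geranic-acid-type chlorides joins the ketene carbonyl carbon to C3 and its α-carbon to the more substituted C8, with suprafacial retention of the alkene geometry (C14 methyl toward the three-carbon bridge, CH2OTBS away from it) and with the alkene face chosen by A(1,3) strain at the allylic OTES centre (H eclipsing the cis-methyl, tether anti to OTES), which sets C3, C7 and C8.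

Step 8
Reactants: 11 bicyclic ketone; 12 dimethyl malonate
Product: 14 dimethyl 2-[7-[(tert-butyldimethylsilyloxy)methyl]-4-hydroxy-7-methyl-2-methylidenebicyclo[3.1.1]heptan-6-ylidene]propanedioate (ring configuration as in 11), via triethylsilyl ether 13 (not isolated)
Conditions: TiCl4, pyridine, THF, 0 °C → rt; work-up, then HF·pyridine, pyridine, THF, 0 °C
Reagents that add atoms: none
Why: TiCl4/pyridine Knoevenagel condensation with the strained, non-enolisable cyclobutanone (the only carbonyl electrophile), followed by buffered fluoride, which cleaves the secondary TES ether much faster than the neopentyl TBS ether and frees the C4 hydroxyl as a directing group.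

Step 9
Reactants: 14 alkylidene malonate
Product: 15 dimethyl 2-[7-[(tert-butyldimethylsilyloxy)methyl]-4-hydroxy-2,7-dimethylbicyclo[3.1.1]heptan-6-yl]propanedioate (malonyl group on C2 of the skeleton cis to the CH2OTBS group of C8, C15 methyl syn to C8, other centres as in 11)
Conditions: H2 (1–4 atm), [Ir(cod)(PCy3)(py)]PF6 (10 mol %), CH2Cl2, rt
Reagents that add atoms: none
Why: Hydroxyl-directed hydrogenation with the cationic iridium catalyst, which reduces tetrasubstituted alkenes: iridium held by the C4 hydroxyl should deliver H2 to C2 from the face of the three-carbon bridge, so the malonyl carbon is pushed to the face that looks at C9 (cis-1,3 across the cyclobutane), and the exocyclic methylene is reduced from the same, less hindered face (its temporary C6 centre is removed in step 24).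

Step 10
Reactants: 15 hydroxy malonate
Product: 16 dimethyl 2-[7-[(tert-butyldimethylsilyloxy)methyl]-2,7-dimethyl-4-(triisopropylsilyloxy)bicyclo[3.1.1]heptan-6-yl]propanedioate
Conditions: iPr3SiOSO2CF3, 2,6-lutidine, CH2Cl2, −78 → 0 °C
Reagents that add atoms: triisopropylsilyl trifluoromethanesulfonate CC(C)[Si](OS(=O)(=O)C(F)(F)F)(C(C)C)C(C)C
Why: Silylation with the triflate protects the hindered secondary alcohol as the robust TIPS ether, which should survive all later fluoride and hydride steps until step 23.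

Step 11
Reactants: 16 malonate
Product: 17 dimethyl 2-methyl-2-[7-[(tert-butyldimethylsilyloxy)methyl]-2,7-dimethyl-4-(triisopropylsilyloxy)bicyclo[3.1.1]heptan-6-yl]propanedioate
Conditions: NaH, MeI, DMF, 0 °C → rt
Reagents that add atoms: iodomethane CI
Why: Malonate alkylation; C1 becomes a prochiral quaternary carbon with two identical ester groups, so no stereochemical question arises here.

Step 12
Reactants: 17 methylated malonate
Product: 18 (2R)-3-methoxy-2-methyl-3-oxo-2-[7-[(tert-butyldimethylsilyloxy)methyl]-2,7-dimethyl-4-(triisopropylsilyloxy)bicyclo[3.1.1]heptan-6-yl]propanoic acid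
Conditions: pig liver esterase (a carboxylesterase), 0.5 M phosphate buffer pH 7.5, DMSO (10 vol %), 30 °C; then pH 3, extraction
Reagents that add atoms: water O
Why: Hydrolase (carboxylesterase) desymmetrisation of a prochiral 2-alkyl-2-methylmalonate: the enzyme tells the two ester groups apart through its own chirality, which the almost mirror-symmetric surroundings of C2 cannot do, and large 2-substituents are known to lead to the R half-esters, which sets C1.

Step 13
Reactants: 18 half-ester
Product: 20 methyl (2R)-2-methyl-3-oxo-2-[7-[(tert-butyldimethylsilyloxy)methyl]-2,7-dimethyl-4-(triisopropylsilyloxy)bicyclo[3.1.1]heptan-6-yl]butanoate, via acid chloride 19 (not isolated)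
Conditions: 1-chloro-N,N,2-trimethylprop-1-en-1-amine, CH2Cl2, 0 °C → rt; then Me2CuLi (from MeLi and CuI), Et2O, −78 °C; aq. NH4Cl
Reagents that add atoms: lithium dimethylcuprate [Li+].C[Cu-]C
Why: Neutral acid chloride formation and acyl substitution by a Gilman cuprate should give the methyl ketone without touching the methyl ester or the product ketone at −78 °C, and the quaternary C1 cannot epimerise.

Step 14
Reactants: 20 β-keto ester
Product: 21 methyl (2R)-2-[7-(hydroxymethyl)-2,7-dimethyl-4-(triisopropylsilyloxy)bicyclo[3.1.1]heptan-6-yl]-2-methyl-3-oxobutanoate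
Conditions: HF·pyridine, pyridine, THF, 0 °C
Reagents that add atoms: none
Why: Buffered HF·pyridine cleaves the primary TBS ether selectively in the presence of the secondary TIPS ether; the alcohol is oxidised at once to limit lactonisation onto the nearby ester.

Step 15
Reactants: 21 primary alcohol
Product: 22 methyl (2R)-2-[7-formyl-2,7-dimethyl-4-(triisopropylsilyloxy)bicyclo[3.1.1]heptan-6-yl]-2-methyl-3-oxobutanoate
Conditions: Dess–Martin periodinane, pyridine, CH2Cl2, 0 °C → rt
Reagents that add atoms: none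
Why: Dess–Martin oxidation of the neopentyl alcohol should give the non-enolisable aldehyde under buffered conditions.

Step 16
Reactants: 22 keto ester aldehyde
Product: 24 keto lactone (C9–C10 bond closed; lactone from O9 to the C12 carbonyl; ketone at C11; 4-OTIPS), via lithium aldolate 23 (not isolated)
Conditions: LiN(SiMe3)2 (1.05 equiv), THF (0.01 M), −78 → −20 °C; AcOH at −20 °C
Reagents that add atoms: none
Why: LiN(SiMe3)2 can deprotonate only the methyl ketone (C10), since the aldehyde carbon C9 hangs on quaternary C8 and C1 is quaternary, and the lithium enolate adds to the aldehyde that the cyclobutane holds cis-1,3 to it: an intramolecular aldol addition of the 7-(enolendo)-exo-trig type that closes the cycloheptane by the C9–C10 bond. The lithium aldolate 23 then attacks the C12 methyl ester (7-exo-trig acyl substitution), so the whole is an aldol–lactonisation cascade, the closest known type being tandem aldol–lactonisations of keto esters. C9 is the only new stereocentre: lithium bridges the enolate oxygen, the ester carbonyl on C1 and the aldehyde oxygen, which places O9 on the side of C12, and only this epimer can lactonise, because in the lactone bicycle C9 and C1 are both bridgeheads with H and CH3 pointing outward. The other aldolate cannot be trapped and returns through retro-aldol, so kinetic chelation and the thermodynamic trap point the same way. The step needs regioselective enolisation (secured by the absence of any other acidic C–H) and face selectivity at C9 (secured by the C1 centre from step 12). The cold AcOH quench removes lithium methoxide before it can eliminate the β-acyloxy ketone.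

Step 17
Reactants: 24 keto lactone
Product: 25 hydroxy lactone (C11–OH trans to O9 and to C12)
Conditions: NaBH4, CeCl3·7H2O, MeOH/THF, −78 °C
Reagents that add atoms: none
Why: Luche-type borohydride reduction of the ketone, in which the face of C11=O that looks at the cyclobutane (C7–H) is blocked and hydride should enter over the flat lactone bridge, so O11 ends trans to O9 and to C12.

Step 18
Reactants: 25 hydroxy lactone
Product: 26 C11 triethylsilyl ether of the hydroxy lactone
Conditions: Et3SiOSO2CF3, 2,6-lutidine, CH2Cl2, −78 → 0 °C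
Reagents that add atoms: triethylsilyl trifluoromethanesulfonate CC[Si](CC)(CC)OS(=O)(=O)C(F)(F)F
Why: Silylation of the free hydroxyl keeps O11 distinct from the two oxygens that are still tied up in the lactone.

Step 19
Reactants: 26 silyl ether lactone
Product: 27 diol (C9–OH and C12H2–OH free; C11–OTES; C4–OTIPS)
Conditions: LiAlH4, THF, 0 °C; Na2SO4·10H2O
Reagents that add atoms: none
Why: Hydride reduction of the lactone frees O9–H and C12H2–OH together while the silyl ethers are untouched.

Step 20
Reactants: 27 diol; 28 angelic acid ((Z)-2-methylbut-2-enoic acid)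
Product: 29 9,12-bis-angelate (C11–OTES; C4–OTIPS)
Conditions: 28 (4 equiv), 2,4,6-trichlorobenzoyl chloride, Et3N, toluene, rt; then 27, toluene, 80 °C
Reagents that add atoms: none
Why: Yamaguchi-type mixed-anhydride esterification without nucleophilic catalyst, the usual way to make angelates without Z to E isomerisation, should acylate both the primary and the secondary hydroxyl.

Step 21
Reactants: 29 bis-angelate
Product: 30 C11 alcohol of the bis-angelate
Conditions: HF·pyridine, pyridine, THF, 0 °C
Reagents that add atoms: none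
Why: The triethylsilyl ether is cleaved by buffered HF·pyridine far faster than the TIPS ether.

Step 22
Reactants: 30 alcohol
Product: 31 C11 acetate (C4–OTIPS)
Conditions: Ac2O, pyridine, DMAP (cat.), CH2Cl2, rt
Reagents that add atoms: acetic anhydride CC(=O)OC(C)=O
Why: Standard acetylation of the secondary alcohol; the formed angelate esters are not isomerised under these mild conditions.

Step 23
Reactants: 31 acetate
Product: 32 C4 alcohol (dihydro-4-hydroxy precursor of the target)
Conditions: HF·pyridine, THF/MeCN, rt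
Reagents that add atoms: none
Why: Fluoride cleavage of the TIPS ether under mildly acidic conditions that the three esters tolerate.

Step 24
Reactants: 32 C4 alcohol
Product: 34 target CNP0364726.1, via saturated ketone 33 (not isolated)
Conditions: IBX (2-iodoxybenzoic acid, 3–4 equiv), DMSO, rt → 70 °C
Reagents that add atoms: none
Why: IBX oxidises the alcohol to the ketone and on warming dehydrogenates it (IBX ketone dehydrogenation), the ketone being enolisable only toward C5 because C3 is a bridgehead, so the C5=C6 enone should form regioselectively and the temporary C6 centre disappears.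

Compound list
1 | methyl 3-methylbut-2-enoate | COC(=O)C=C(C)C | starting material
2 | (1Z)-tert-butyl[(1-methoxy-3-methylbuta-1,3-dien-1-yl)oxy]dimethylsilane | C=C(C)/C=C(\O[Si](C)(C)C(C)(C)C)OC | intermediate
3 | 3-methylbut-2-enal | CC(C)=CC=O | starting material
4 | methyl (2E,5S)-5-hydroxy-3,7-dimethylocta-2,6-dienoate | COC(=O)/C=C(\C)C[C@H](O)C=C(C)C | intermediate
5 | methyl (2E,5S)-3,7-dimethyl-5-(triethylsilyloxy)octa-2,6-dienoate | COC(=O)/C=C(\C)C[C@H](O[Si](CC)(CC)CC)C=C(C)C | intermediate
6 | methyl (2E,5S,6E)-8-hydroxy-3,7-dimethyl-5-(triethylsilyloxy)octa-2,6-dienoate | COC(=O)/C=C(\C)C[C@H](O[Si](CC)(CC)CC)/C=C(\C)CO | intermediate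
7 | methyl (2E,5S,6E)-8-(tert-butyldimethylsilyloxy)-3,7-dimethyl-5-(triethylsilyloxy)octa-2,6-dienoate | COC(=O)/C=C(\C)C[C@H](O[Si](CC)(CC)CC)/C=C(\C)CO[Si](C)(C)C(C)(C)C | intermediate
8 | potassium (2E,5S,6E)-8-(tert-butyldimethylsilyloxy)-3,7-dimethyl-5-(triethylsilyloxy)octa-2,6-dienoate | [K+].[O-]C(=O)/C=C(\C)C[C@H](O[Si](CC)(CC)CC)/C=C(\C)CO[Si](C)(C)C(C)(C)C | intermediate
9 | (2E,5S,6E)-8-(tert-butyldimethylsilyloxy)-3,7-dimethyl-5-(triethylsilyloxy)octa-2,6-dienoyl chloride | ClC(=O)/C=C(\C)C[C@H](O[Si](CC)(CC)CC)/C=C(\C)CO[Si](C)(C)C(C)(C)C | intermediate (not isolated)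
10 | (5S,6E)-8-(tert-butyldimethylsilyloxy)-7-methyl-3-methylidene-5-(triethylsilyloxy)octa-1,6-dien-1-one (vinylketene) | O=C=CC(=C)C[C@H](O[Si](CC)(CC)CC)/C=C(\C)CO[Si](C)(C)C(C)(C)C | intermediate (not isolated)
11 | (1R,4S,5R,7R)-7-[(tert-butyldimethylsilyloxy)methyl]-7-methyl-2-methylidene-4-(triethylsilyloxy)bicyclo[3.1.1]heptan-6-one | O=C1[C@H]2[C@@H](O[Si](CC)(CC)CC)CC(=C)[C@@H]1[C@@]2(C)CO[Si](C)(C)C(C)(C)C | intermediate
12 | dimethyl malonate | COC(=O)CC(=O)OC | starting material
13 | dimethyl 2-[7-[(tert-butyldimethylsilyloxy)methyl]-7-methyl-2-methylidene-4-(triethylsilyloxy)bicyclo[3.1.1]heptan-6-ylidene]propanedioate, ring configuration as in 11 | COC(=O)C(C(=O)OC)=C1[C@H]2[C@@H](O[Si](CC)(CC)CC)CC(=C)[C@@H]1[C@@]2(C)CO[Si](C)(C)C(C)(C)C | intermediate (not isolated)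
14 | dimethyl 2-[7-[(tert-butyldimethylsilyloxy)methyl]-4-hydroxy-7-methyl-2-methylidenebicyclo[3.1.1]heptan-6-ylidene]propanedioate, ring configuration as in 11 | COC(=O)C(C(=O)OC)=C1[C@H]2[C@@H](O)CC(=C)[C@@H]1[C@@]2(C)CO[Si](C)(C)C(C)(C)C | intermediate
15 | dimethyl 2-[7-[(tert-butyldimethylsilyloxy)methyl]-4-hydroxy-2,7-dimethylbicyclo[3.1.1]heptan-6-yl]propanedioate; malonyl group cis to CH2OTBS across the cyclobutane, 2-methyl syn to the C7 bridge | COC(=O)C(C(=O)OC)[C@@H]1[C@H]2[C@@H](O)C[C@H](C)[C@@H]1[C@@]2(C)CO[Si](C)(C)C(C)(C)C | intermediate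
16 | 4-O-triisopropylsilyl ether of 15 | COC(=O)C(C(=O)OC)[C@@H]1[C@H]2[C@@H](O[Si](C(C)C)(C(C)C)C(C)C)C[C@H](C)[C@@H]1[C@@]2(C)CO[Si](C)(C)C(C)(C)C | intermediate
17 | dimethyl 2-methyl-2-[7-[(tert-butyldimethylsilyloxy)methyl]-2,7-dimethyl-4-(triisopropylsilyloxy)bicyclo[3.1.1]heptan-6-yl]propanedioate | COC(=O)C(C)(C(=O)OC)[C@@H]1[C@H]2[C@@H](O[Si](C(C)C)(C(C)C)C(C)C)C[C@H](C)[C@@H]1[C@@]2(C)CO[Si](C)(C)C(C)(C)C | intermediate
18 | (2R)-3-methoxy-2-methyl-3-oxo-2-[7-[(tert-butyldimethylsilyloxy)methyl]-2,7-dimethyl-4-(triisopropylsilyloxy)bicyclo[3.1.1]heptan-6-yl]propanoic acid | COC(=O)[C@@](C)(C(=O)O)[C@@H]1[C@H]2[C@@H](O[Si](C(C)C)(C(C)C)C(C)C)C[C@H](C)[C@@H]1[C@@]2(C)CO[Si](C)(C)C(C)(C)C | intermediate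
19 | acid chloride of 18 | COC(=O)[C@@](C)(C(=O)Cl)[C@@H]1[C@H]2[C@@H](O[Si](C(C)C)(C(C)C)C(C)C)C[C@H](C)[C@@H]1[C@@]2(C)CO[Si](C)(C)C(C)(C)C | intermediate (not isolated)
20 | methyl (2R)-2-methyl-3-oxo-2-[7-[(tert-butyldimethylsilyloxy)methyl]-2,7-dimethyl-4-(triisopropylsilyloxy)bicyclo[3.1.1]heptan-6-yl]butanoate | COC(=O)[C@@](C)(C(C)=O)[C@@H]1[C@H]2[C@@H](O[Si](C(C)C)(C(C)C)C(C)C)C[C@H](C)[C@@H]1[C@@]2(C)CO[Si](C)(C)C(C)(C)C | intermediate
21 | methyl (2R)-2-[7-(hydroxymethyl)-2,7-dimethyl-4-(triisopropylsilyloxy)bicyclo[3.1.1]heptan-6-yl]-2-methyl-3-oxobutanoate | COC(=O)[C@@](C)(C(C)=O)[C@@H]1[C@H]2[C@@H](O[Si](C(C)C)(C(C)C)C(C)C)C[C@H](C)[C@@H]1[C@@]2(C)CO | intermediate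
22 | methyl (2R)-2-[7-formyl-2,7-dimethyl-4-(triisopropylsilyloxy)bicyclo[3.1.1]heptan-6-yl]-2-methyl-3-oxobutanoate | COC(=O)[C@@](C)(C(C)=O)[C@@H]1[C@H]2[C@@H](O[Si](C(C)C)(C(C)C)C(C)C)C[C@H](C)[C@@H]1[C@@]2(C)C=O | intermediate
23 | lithium aldolate (C9–O–Li, C11 ketone, C12 methyl ester, O9 cis to C12) | COC(=O)[C@]1(C)[C@@H]2[C@H]3[C@@H](O[Si](C(C)C)(C(C)C)C(C)C)C[C@H](C)[C@@H]2[C@@]3(C)[C@H]([O-])CC1=O.[Li+] | intermediate (not isolated)
24 | keto lactone (O9–C12 lactone, C11 ketone, 4-OTIPS, saturated C5–C6) | O=C1[C@]2(C)[C@@H]3[C@H]4[C@@H](O[Si](C(C)C)(C(C)C)C(C)C)C[C@H](C)[C@@H]3[C@@]4(C)[C@H](O1)CC2=O | intermediate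
25 | hydroxy lactone (C11–OH trans to O9) | O=C1[C@]2(C)[C@@H]3[C@H]4[C@@H](O[Si](C(C)C)(C(C)C)C(C)C)C[C@H](C)[C@@H]3[C@@]4(C)[C@H](O1)C[C@H]2O | intermediate
26 | C11 triethylsilyl ether of 25 | O=C1[C@]2(C)[C@@H]3[C@H]4[C@@H](O[Si](C(C)C)(C(C)C)C(C)C)C[C@H](C)[C@@H]3[C@@]4(C)[C@H](O1)C[C@H]2O[Si](CC)(CC)CC | intermediate
27 | diol (C9–OH, C12–OH; C11–OTES; C4–OTIPS) | OC[C@]1(C)[C@@H]2[C@H]3[C@@H](O[Si](C(C)C)(C(C)C)C(C)C)C[C@H](C)[C@@H]2[C@@]3(C)[C@H](O)C[C@H]1O[Si](CC)(CC)CC | intermediate
28 | angelic acid, (Z)-2-methylbut-2-enoic acid | C/C=C(/C)C(=O)O | starting material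
29 | 9,12-bis-angelate (C11–OTES; C4–OTIPS) | C/C=C(/C)C(=O)OC[C@]1(C)[C@@H]2[C@H]3[C@@H](O[Si](C(C)C)(C(C)C)C(C)C)C[C@H](C)[C@@H]2[C@@]3(C)[C@H](OC(=O)/C(C)=C\C)C[C@H]1O[Si](CC)(CC)CC | intermediate
30 | 9,12-bis-angelate with free C11–OH (C4–OTIPS) | C/C=C(/C)C(=O)OC[C@]1(C)[C@@H]2[C@H]3[C@@H](O[Si](C(C)C)(C(C)C)C(C)C)C[C@H](C)[C@@H]2[C@@]3(C)[C@H](OC(=O)/C(C)=C\C)C[C@H]1O | intermediate
31 | 11-acetate 9,12-bis-angelate (C4–OTIPS) | C/C=C(/C)C(=O)OC[C@]1(C)[C@@H]2[C@H]3[C@@H](O[Si](C(C)C)(C(C)C)C(C)C)C[C@H](C)[C@@H]2[C@@]3(C)[C@H](OC(=O)/C(C)=C\C)C[C@H]1OC(C)=O | intermediate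
32 | 11-acetate 9,12-bis-angelate with free C4–OH (5,6-dihydro-4-hydroxy precursor) | C/C=C(/C)C(=O)OC[C@]1(C)[C@@H]2[C@H]3[C@@H](O)C[C@H](C)[C@@H]2[C@@]3(C)[C@H](OC(=O)/C(C)=C\C)C[C@H]1OC(C)=O | intermediate
33 | 5,6-dihydro ketone (C4=O, saturated C5–C6) | C/C=C(/C)C(=O)OC[C@]1(C)[C@@H]2[C@H]3C(=O)C[C@H](C)[C@@H]2[C@@]3(C)[C@H](OC(=O)/C(C)=C\C)C[C@H]1OC(C)=O | intermediate (not isolated)
34 | CNP0364726.1 | C/C=C(/C)C(=O)OC[C@]1(C)[C@@H]2[C@H]3C(=O)C=C(C)[C@@H]2[C@@]3(C)[C@H](OC(=O)/C(C)=C\C)C[C@H]1OC(C)=O | target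

Total step count: 24. Longest linear sequence: 24 steps (1 → 34; 23 steps counted from 3).

Steps most likely to fail

1. Step 12 (esterase desymmetrisation). What may go wrong: slow turnover of the bulky, lipophilic diester, or hydrolysis of both ester groups at similar rates, so that C1 forms with low selectivity. Fallback (catalyst-controlled alkylation instead of an enzyme), setting out from 11 and coming back at 20: Knoevenagel condensation of 11 with methyl acetoacetate (TiCl4, pyridine) gives the silyl-protected alkylidene acetoacetate F1, which buffered HF·pyridine converts into the hydroxy alkylidene acetoacetate F2. Hydroxyl-directed hydrogenation as in step 9 gives the β-keto ester F3 (C1 still enolisable), and iPr3SiOSO2CF3/2,6-lutidine gives its silyl ether F4. Methylation with MeI under phase-transfer catalysis by a chiral N-spiro binaphthyl quaternary ammonium bromide (CsOH·H2O, toluene, −40 °C) sets C1 and should give 20.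

2. Step 9 (directed hydrogenation). What may go wrong: no turnover at the electron-poor, shielded tetrasubstituted alkene, or hydrogen delivery that is not steered by the hydroxyl (ester-bound or undirected), which would give the wrong C2 configuration. Fallback (hydride then separate alkene hydrogenation), setting out from 14 and coming back at 15: NaBH4 in THF turns the free C4 hydroxyl into an alkoxyborohydride that delivers hydride to C2 from the hydroxyl face (conjugate reduction of the alkylidene malonate) and gives the methylidene malonate F5. RhCl(PPh3)3/H2 then reduces only the 1,1-disubstituted exocyclic alkene from the face away from the C14 methyl and should give 15.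

3. Step 16 (key aldol–lactonisation). What may go wrong: β-elimination of the lactone carboxylate from the β-acyloxy ketone by the lithium methoxide set free, retro-Claisen cleavage of the β-keto ester, or lactonisation too slow to trap the right aldolate. Fallback (neutral, reductive enolate formation of the Reformatsky type), setting out from 20 and coming back at 24: LiN(SiMe3)2 then NBS gives the bromomethyl ketone F6; HF·pyridine gives the alcohol F7; Dess–Martin oxidation gives the aldehyde F8. SmI2 (2.2 equiv, THF, −78 → 0 °C) generates a trivalent samarium enolate that adds to the aldehyde through the same chelate, and the samarium aldolate lactonises to 24.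

Further compounds
F1 | step 12 | methyl 2-[7-[(tert-butyldimethylsilyloxy)methyl]-7-methyl-2-methylidene-4-(triethylsilyloxy)bicyclo[3.1.1]heptan-6-ylidene]-3-oxobutanoate (E/Z mixture) | COC(=O)C(C(C)=O)=C1[C@H]2[C@@H](O[Si](CC)(CC)CC)CC(=C)[C@@H]1[C@@]2(C)CO[Si](C)(C)C(C)(C)C
F2 | step 12 | methyl 2-[7-[(tert-butyldimethylsilyloxy)methyl]-4-hydroxy-7-methyl-2-methylidenebicyclo[3.1.1]heptan-6-ylidene]-3-oxobutanoate (E/Z mixture) | COC(=O)C(C(C)=O)=C1[C@H]2[C@@H](O)CC(=C)[C@@H]1[C@@]2(C)CO[Si](C)(C)C(C)(C)C
F3 | step 12 | methyl 2-[7-[(tert-butyldimethylsilyloxy)methyl]-4-hydroxy-2,7-dimethylbicyclo[3.1.1]heptan-6-yl]-3-oxobutanoate (C1 epimers) | COC(=O)C(C(C)=O)[C@@H]1[C@H]2[C@@H](O)C[C@H](C)[C@@H]1[C@@]2(C)CO[Si](C)(C)C(C)(C)C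
F4 | step 12 | methyl 2-[7-[(tert-butyldimethylsilyloxy)methyl]-2,7-dimethyl-4-(triisopropylsilyloxy)bicyclo[3.1.1]heptan-6-yl]-3-oxobutanoate (C1 epimers) | COC(=O)C(C(C)=O)[C@@H]1[C@H]2[C@@H](O[Si](C(C)C)(C(C)C)C(C)C)C[C@H](C)[C@@H]1[C@@]2(C)CO[Si](C)(C)C(C)(C)C
F5 | step 9 | dimethyl 2-[7-[(tert-butyldimethylsilyloxy)methyl]-4-hydroxy-7-methyl-2-methylidenebicyclo[3.1.1]heptan-6-yl]propanedioate | COC(=O)C(C(=O)OC)[C@@H]1[C@H]2[C@@H](O)CC(=C)[C@@H]1[C@@]2(C)CO[Si](C)(C)C(C)(C)C
F6 | step 16 | methyl (2R)-4-bromo-2-methyl-3-oxo-2-[7-[(tert-butyldimethylsilyloxy)methyl]-2,7-dimethyl-4-(triisopropylsilyloxy)bicyclo[3.1.1]heptan-6-yl]butanoate | COC(=O)[C@@](C)(C(=O)CBr)[C@@H]1[C@H]2[C@@H](O[Si](C(C)C)(C(C)C)C(C)C)C[C@H](C)[C@@H]1[C@@]2(C)CO[Si](C)(C)C(C)(C)C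
F7 | step 16 | methyl (2R)-4-bromo-2-[7-(hydroxymethyl)-2,7-dimethyl-4-(triisopropylsilyloxy)bicyclo[3.1.1]heptan-6-yl]-2-methyl-3-oxobutanoate | COC(=O)[C@@](C)(C(=O)CBr)[C@@H]1[C@H]2[C@@H](O[Si](C(C)C)(C(C)C)C(C)C)C[C@H](C)[C@@H]1[C@@]2(C)CO
F8 | step 16 | methyl (2R)-4-bromo-2-[7-formyl-2,7-dimethyl-4-(triisopropylsilyloxy)bicyclo[3.1.1]heptan-6-yl]-2-methyl-3-oxobutanoate | COC(=O)[C@@](C)(C(=O)CBr)[C@@H]1[C@H]2[C@@H](O[Si](C(C)C)(C(C)C)C(C)C)C[C@H](C)[C@@H]1[C@@]2(C)C=O
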